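## Retrosynthetic overview

1. Target 18 (locants: carboxyl carbon C1; ring carbons C3–C6 with the O–O bridge between C3 and C6; side chain C7–C14) ⇐ 17 by diimide reduction of a C4 vinyl group, i.e. the C4 ethyl group is carried one oxidation level higher so that C4 can serve as an allyl terminus.
2. 17 ⇐ lactone 15 + triene 9 in one operation: C4–C5 bond by attack of the diene on a π-allyl iridium electrophile, then O–C6 bond by capture of the resulting allyl cation by the peroxide oxygen. The 1,2-dioxane is the only ring of the target and is formed here; the lactone ring of 15 is temporary.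
3. Enabling features: in 15 the five-membered lactone ring C1(=O)–C2–C3–C4–O (a γ-vinyl-γ-butyrolactone, absent from the target), whose allylic C4–O bond ionises and releases the C1 carboxylate; in 9 the 2,4-dialkyl-1,3-diene C5=C6–C7=C8, nucleophilic at C5 and giving a C6–C7–C8 allyl cation whose C6 terminus lies six atoms from the tert-butylperoxy oxygen.
4. 9 ⇐ Negishi coupling of alkenyl iodide 8 ⇐ syn-carbocupration/iodination of alkyne 6 ⇐ aldehyde 5 ⇐ Johnson–Claisen ester 4 (C10 by chirality transfer) ⇐ allylic alcohol 2 ⇐ (E)-pent-2-enal 1.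
5. 15 ⇐ aldehyde 13 + vinylmagnesium bromide ⇐ peroxy diester 12 ⇐ dimethyl D-malate 10 (C3 by SN2 inversion with tert-butyl hydroperoxide).

Key step: step 10

Assumption: the sense of induction of the (+)-amino-alcohol catalyst in step 1 and of the (S)-phosphoramidite–olefin ligand in step 10 is taken by analogy with simple substrates; should either prove opposite, the other enantiomer of that catalyst is used.

## Route

Step 1
Reactants: 1 (2E)-pent-2-enal
Product: 2 (3R,4E)-hept-4-en-3-ol
Conditions: Et2Zn, (+)-3-exo-morpholinoisoborneol [(+)-MIB, 4 mol%], hexane–toluene, 0 °C; aq. HCl (1 M), 0 °C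
Reagents that add atoms: diethylzinc, CC[Zn]CC
Why: Amino-alcohol-catalysed enantioselective 1,2-addition of a dialkylzinc to an enal, in which the chiral zinc aminoalkoxide should deliver ethyl to the Re face of the aldehyde and so set the 3R carbinol that is later relayed to C10.

Step 2
Reactants: 2 (3R,4E)-hept-4-en-3-ol
Product: 4 ethyl (3R,4E)-3-ethylhept-4-enoate, via ketene acetal 3 (not isolated)
Conditions: MeC(OEt)3, EtCO2H (cat.), 140 °C, ethanol distilled off
Reagents that add atoms: triethyl orthoacetate, CC(OCC)(OCC)OCC
Why: Johnson–Claisen rearrangement, in which the mixed ketene acetal 3 reacts through a chair transition state with the carbinol ethyl group equatorial, so that the 3R centre of 2 is transferred suprafacially to the new 3R centre of 4 (C10 of the target) and the new alkene is formed E.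

Step 3
Reactants: 4 ethyl (3R,4E)-3-ethylhept-4-enoate
Product: 5 (3R,4E)-3-ethylhept-4-enal
Conditions: i-Bu2AlH, CH2Cl2, −78 °C; aq. potassium sodium tartrate
Reagents that add atoms: none
Why: Partial reduction of an ester with i-Bu2AlH at low temperature stops at the aluminium hemiacetal, which gives the aldehyde on work-up, and the β stereocentre cannot epimerise.

Step 4
Reactants: 5 (3R,4E)-3-ethylhept-4-enal
Product: 6 (4R,5E)-4-ethyloct-5-en-1-yne
Conditions: dimethyl (1-diazo-2-oxopropyl)phosphonate, K2CO3, MeOH, 0 °C to 23 °C
Reagents that add atoms: dimethyl (1-diazo-2-oxopropyl)phosphonate, COP(=O)(OC)C(=[N+]=[N-])C(C)=O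
Why: Ohira–Bestmann (Seyferth–Gilbert) homologation, in which the diazomethylphosphonate anion formed in situ converts the aldehyde into the terminal alkyne by olefination, loss of N2 and 1,2-hydride shift under conditions that leave the alkene and the stereocentre untouched.

Step 5
Reactants: 6 (4R,5E)-4-ethyloct-5-en-1-yne
Product: 8 (1E,4R,5E)-2,4-diethyl-1-iodoocta-1,5-diene, via alkenylcopper 7 (not isolated)
Conditions: EtMgBr, CuBr·SMe2, Et2O–Me2S, −45 °C; then 6, −25 °C; then I2, THF, −78 °C to 0 °C
Reagents that add atoms: ethylmagnesium bromide, CC[Mg]Br; iodine, II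
Why: Syn-carbocupration of a terminal alkyne by an alkylcopper–magnesium bromide reagent places ethyl on the internal carbon and copper on the terminal carbon on the same side, and iodinolysis with retention gives the E alkenyl iodide that fixes the C7=C8 geometry.

Step 6
Reactants: 8 (1E,4R,5E)-2,4-diethyl-1-iodoocta-1,5-diene
Product: 9 (3E,6R,7E)-2,4,6-triethyldeca-1,3,7-triene
Conditions: CH2=C(Et)MgBr, ZnCl2, THF, 0 °C; then 8, Pd(PPh3)4 (3 mol%), THF, 23 °C
Reagents that add atoms: but-1-en-2-ylmagnesium bromide, C=C(CC)[Mg]Br
Why: Negishi coupling of an alkenyl iodide with an alkenylzinc halide under zerovalent palladium catalysis proceeds with retention of alkene geometry and gives the 2,4-disubstituted 1,3-diene.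

Step 7
Reactants: 10 dimethyl (2R)-2-hydroxybutanedioate (dimethyl D-malate)
Product: 12 dimethyl (2S)-2-(tert-butylperoxy)butanedioate, via triflate 11 (not isolated)
Conditions: Tf2O, 2,6-lutidine, CH2Cl2, −78 °C; then t-BuOOH (anhydrous, in decane), K2CO3, −40 °C to 0 °C
Reagents that add atoms: tert-butyl hydroperoxide, CC(C)(C)OO
Why: O-Triflation followed by SN2 alkylation of the hydroperoxide at the α-carbon of the ester should invert the 2R alcohol cleanly to the 2S peroxide (the future C3), the weak heterogeneous base and low temperature being chosen to suppress elimination to fumarate and Kornblum–DeLaMare fragmentation.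

Step 8
Reactants: 12 dimethyl (2S)-2-(tert-butylperoxy)butanedioate
Product: 13 methyl (3S)-3-(tert-butylperoxy)-4-oxobutanoate
Conditions: i-Bu2AlH (1.0 equiv), CH2Cl2, −78 °C; MeOH, then aq. potassium sodium tartrate
Reagents that add atoms: none
Why: Low-temperature half-reduction with i-Bu2AlH is expected to select the ester α to the electron-withdrawing peroxy oxygen, which is the more electrophilic and forms the more stable chelated aluminium hemiacetal (by analogy with α-alkoxy succinates), while the hindered tert-butyl peroxide should survive at −78 °C.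

Step 9
Reactants: 13 methyl (3S)-3-(tert-butylperoxy)-4-oxobutanoate
Product: 15 (4S,5RS)-4-(tert-butylperoxy)-5-ethenyloxolan-2-one, via hydroxy ester 14 (not isolated)
Conditions: CH2=CHMgBr (1.1 equiv), THF, −78 °C; aq. NH4Cl; then PPTS (cat.), CH2Cl2, 23 °C
Reagents that add atoms: vinylmagnesium bromide, C=C[Mg]Br
Why: Grignard 1,2-addition to the aldehyde followed by lactonisation of the γ-hydroxy ester gives the γ-vinyl-γ-butyrolactone, and the new carbinol centre may form as a mixture because it is planarised in step 10.

Step 10
Reactants: 15 (4S,5RS)-4-(tert-butylperoxy)-5-ethenyloxolan-2-one; 9 (3E,6R,7E)-2,4,6-triethyldeca-1,3,7-triene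
Product: 17 2-[(3S,4S,6S)-4-ethenyl-6-ethyl-6-[(1E,4R,5E)-2,4-diethylocta-1,5-dien-1-yl]-1,2-dioxan-3-yl]acetic acid, via allyl cation 16 (not isolated)
Conditions: [Ir(cod)Cl]2 (4 mol%), (S)-BINOL-derived dibenz[b,f]azepine phosphoramidite (P,olefin ligand, 16 mol%), Zn(OTf)2 (20 mol%), 15 (1.3 equiv), ClCH2CH2Cl, 25 °C
Reagents that add atoms: none
Why: Proposed new method: mechanistic reasoning – the monovalent iridium catalyst, helped by Zn(OTf)2 on the lactone carbonyl, ionises the allylic C4–O bond of 15 to a π-allyl complex of trivalent iridium that carries the C1 carboxylate, the unhindered CH2 terminus (C5) of the electron-rich diene unit of 9 attacks the substituted allyl terminus C4, and the bis-tertiary allyl cation 16 (C6–C7–C8) is captured at C6 by the distal tert-butylperoxy oxygen, the peroxonium ion then losing 2-methylpropene irreversibly. The closest known reaction types are the iridium–phosphoramidite allylic substitution of branched allylic alcohols by 1,1-disubstituted alkenes (branched-selective and enantioconvergent) together with iridium-initiated cation–olefin cyclisation, the opening of γ-vinyl lactones to π-allyl metal carboxylates, and the dealkylative capture of cations by tert-butyl peroxides as in electrophile-induced cycloperoxidation and peroxycarbenium–alkene annulation, so each elementary event has precedent and only their union is new. The 1,2-dioxane is closed in the 6-exo mode on the C6 terminus of the allyl cation, closure at C8 would need an eight-membered ring, and attack by the inner peroxide oxygen would give a five-membered peroxonium ion that cannot dealkylate and reverts. C4 is set by the ligand, which decides the face of the allyl unit attacked anti to iridium whatever the configuration of the carbinol carbon of 15 (the epimeric complexes equilibrate), and C6 is set in a chair-like closure with the C3 and C4 substituents equatorial, in which the flat alkenyl arm (its first atom carries only hydrogen) takes the axial site beside C5–C4 and ethyl the equatorial one, while C7=C8 stays E because the allyl cation should not rotate before capture. The step needs branched instead of linear attack on the allyl unit (secured by iridium), reaction of 9 through C5 and not through C8 or the isolated C11=C12 alkene (secured by the 1,1-disubstituted terminus that leads to the stabilised cation), and peroxide capture ahead of proton loss or closure of the carboxylate to a seven-membered lactone (secured by the six-membered geometry and by the reversibility of lactone formation under the Lewis acid).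

Step 11
Reactants: 17 2-[(3S,4S,6S)-4-ethenyl-6-ethyl-6-[(1E,4R,5E)-2,4-diethylocta-1,5-dien-1-yl]-1,2-dioxan-3-yl]acetic acid
Product: 18 2-[(3S,4R,6S)-4,6-diethyl-6-[(1E,4R,5E)-2,4-diethylocta-1,5-dien-1-yl]-1,2-dioxan-3-yl]acetic acid
Conditions: KO2CN=NCO2K (in portions until the vinyl group is consumed), AcOH, MeOH–CH2Cl2, −20 °C to 0 °C
Reagents that add atoms: none
Why: Diimide reduction (concerted syn transfer of H2 from HN=NH) should reduce the unhindered monosubstituted vinyl group much faster than the trisubstituted C7=C8 and the allylically branched 1,2-disubstituted C11=C12 alkenes and leaves the O–O bond and all stereocentres untouched.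

## Compound list

1 | (2E)-pent-2-enal | CC/C=C/C=O | starting material
2 | (3R,4E)-hept-4-en-3-ol | CC[C@@H](O)/C=C/CC | intermediate
3 | (3R,4E)-3-[(1-ethoxyethenyl)oxy]hept-4-ene (mixed ketene acetal) | CC[C@@H](OC(=C)OCC)/C=C/CC | intermediate (not isolated)
4 | ethyl (3R,4E)-3-ethylhept-4-enoate | CC/C=C/[C@H](CC)CC(=O)OCC | intermediate
5 | (3R,4E)-3-ethylhept-4-enal | CC/C=C/[C@H](CC)CC=O | intermediate
6 | (4R,5E)-4-ethyloct-5-en-1-yne | CC/C=C/[C@H](CC)CC#C | intermediate
7 | [(1E,4R,5E)-2,4-diethylocta-1,5-dien-1-yl]copper (MgBr2 complex) | CC/C=C/[C@H](CC)C/C(=C/[Cu])CC | intermediate (not isolated)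
8 | (1E,4R,5E)-2,4-diethyl-1-iodoocta-1,5-diene | CC/C=C/[C@H](CC)C/C(=C/I)CC | intermediate
9 | (3E,6R,7E)-2,4,6-triethyldeca-1,3,7-triene | CC/C=C/[C@H](CC)C/C(=C/C(CC)=C)CC | intermediate
10 | dimethyl (2R)-2-hydroxybutanedioate (dimethyl D-malate) | COC(=O)[C@@H](CC(=O)OC)O | starting material
11 | dimethyl (2R)-2-[(trifluoromethanesulfonyl)oxy]butanedioate | COC(=O)[C@@H](CC(=O)OC)OS(=O)(=O)C(F)(F)F | intermediate (not isolated)
12 | dimethyl (2S)-2-(tert-butylperoxy)butanedioate | COC(=O)[C@H](CC(=O)OC)OOC(C)(C)C | intermediate
13 | methyl (3S)-3-(tert-butylperoxy)-4-oxobutanoate | O=C[C@H](CC(=O)OC)OOC(C)(C)C | intermediate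
14 | methyl (3S,4RS)-3-(tert-butylperoxy)-4-hydroxyhex-5-enoate | C=CC(O)[C@H](CC(=O)OC)OOC(C)(C)C | intermediate (not isolated)
15 | (4S,5RS)-4-(tert-butylperoxy)-5-ethenyloxolan-2-one | C=CC1OC(=O)C[C@@H]1OOC(C)(C)C | intermediate
16 | allyl cation–carboxylate zwitterion formed after C4–C5 bond formation | CC/C=C/[C@H](CC)C/C(=C/[C+](CC)C[C@@H](C=C)[C@H](CC(=O)[O-])OOC(C)(C)C)CC | intermediate (not isolated)
17 | 2-[(3S,4S,6S)-4-ethenyl-6-ethyl-6-[(1E,4R,5E)-2,4-diethylocta-1,5-dien-1-yl]-1,2-dioxan-3-yl]acetic acid | CC/C=C/[C@H](CC)C/C(=C/[C@]1(CC)C[C@@H](C=C)[C@H](CC(=O)O)OO1)CC | intermediate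
18 | 2-[(3S,4R,6S)-4,6-diethyl-6-[(1E,4R,5E)-2,4-diethylocta-1,5-dien-1-yl]-1,2-dioxan-3-yl]acetic acid | CC/C=C/[C@H](CC)C/C(=C/[C@]1(CC)C[C@@H](CC)[C@H](CC(=O)O)OO1)CC | target

## Step count and risks

Total step count: 11. Longest linear sequence: 8 steps (steps 1–6, 10, 11).

Steps most likely to fail:

Step 10 (new method). The phosphoramidite–iridium catalyst may be consumed by the O–O bond or sequestered by the conjugated diene. Allyl cation 16 may lose a proton to a triene before the weakly nucleophilic tert-butylperoxy oxygen captures it. Facial selectivity at C6 may be low. The fallback uses known chemistry only, sets out from 9 and comes back at 18. It makes the same two bonds by the aerobic manganese-mediated peroxycyclisation of a 1,3-dicarbonyl compound with an alkene. tert-Butyl 2-formylbutanoate F1 (from tert-butyl butanoate, LDA and ethyl formate) and 9 with Mn(OAc)3 (trivalent manganese, catalytic) under air in AcOH at 23 °C should give the dioxanol ester F2, by radical addition of C4 to C5, capture of O2 at C6 and closure of the hydroperoxide on the aldehyde. TFA in CH2Cl2 cleaves the tert-butyl ester and the β-formyl acid of the ring-opened tautomer loses CO2, giving the dioxanol F3, in which C4 can equilibrate to the 3,4-trans arrangement. Ac2O–pyridine gives the acetate F4. TMSOTf and 1-(tert-butyldimethylsilyloxy)-1-methoxyethene in CH2Cl2 at −78 °C add the acetate arm to the peroxycarbenium ion trans to the C4 ethyl group, giving the methyl ester F5, and LiOH in THF–water gives 18. This fallback gives up control at C6, so the wanted diastereomer has to be separated.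

Step 9. The α-peroxy aldehyde may undergo base-induced Kornblum–DeLaMare fragmentation or epimerisation, and the Grignard reagent may attack the O–O bond. The fallback sets out from 13 and comes back at 17. Wittig reaction of 13 with (triphenylphosphoranylidene)acetaldehyde gives the E-enal F6 without any basic organometallic. NaBH4–CeCl3·7H2O (Luche reduction) gives the linear allylic alcohol F7. F7 then takes the place of 15 under the conditions of step 10 with 9 (linear and branched allylic alcohols lead to the same π-allyl iridium intermediate) and should give the methyl ester F8, which LiOH hydrolyses to 17.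

Step 8. The hydride may attack the wrong ester or over-reduce to the alcohol. The fallback sets out from 12 and comes back at 15, and tells the two carboxyl groups apart before any hydride is used. Pig liver esterase in pH 7 buffer should hydrolyse the unhindered CH2CO2Me ester to the mono-acid F9, whose carboxylate is inert to i-Bu2AlH. Reduction (2.2 equiv, −78 °C) can then only give the aldehyde acid F10. Vinylmagnesium bromide (2.2 equiv, −78 °C) and acidification give 15 by lactonisation.

Further compounds
F1 | step 10 | tert-butyl 2-formylbutanoate | CCC(C=O)C(=O)OC(C)(C)C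
F2 | step 10 | tert-butyl 4,6-diethyl-6-[(1E,4R,5E)-2,4-diethylocta-1,5-dien-1-yl]-3-hydroxy-1,2-dioxane-4-carboxylate (dioxanol ester) | CC/C=C/[C@H](CC)C/C(=C/C1(CC)CC(CC)(C(=O)OC(C)(C)C)C(O)OO1)CC
F3 | step 10 | 4,6-diethyl-6-[(1E,4R,5E)-2,4-diethylocta-1,5-dien-1-yl]-1,2-dioxan-3-ol (dioxanol) | CC/C=C/[C@H](CC)C/C(=C/C1(CC)CC(CC)C(O)OO1)CC
F4 | step 10 | 4,6-diethyl-6-[(1E,4R,5E)-2,4-diethylocta-1,5-dien-1-yl]-1,2-dioxan-3-yl acetate | CC/C=C/[C@H](CC)C/C(=C/C1(CC)CC(CC)C(OC(C)=O)OO1)CC
F5 | step 10 | methyl 2-[(3S,4R,6S)-4,6-diethyl-6-[(1E,4R,5E)-2,4-diethylocta-1,5-dien-1-yl]-1,2-dioxan-3-yl]acetate | CC/C=C/[C@H](CC)C/C(=C/[C@]1(CC)C[C@@H](CC)[C@H](CC(=O)OC)OO1)CC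
F6 | step 9 | methyl (3S,4E)-3-(tert-butylperoxy)-6-oxohex-4-enoate | O=C/C=C/[C@H](CC(=O)OC)OOC(C)(C)C
F7 | step 9 | methyl (3S,4E)-3-(tert-butylperoxy)-6-hydroxyhex-4-enoate | OC/C=C/[C@H](CC(=O)OC)OOC(C)(C)C
F8 | step 9 | methyl 2-[(3S,4S,6S)-4-ethenyl-6-ethyl-6-[(1E,4R,5E)-2,4-diethylocta-1,5-dien-1-yl]-1,2-dioxan-3-yl]acetate | CC/C=C/[C@H](CC)C/C(=C/[C@]1(CC)C[C@@H](C=C)[C@H](CC(=O)OC)OO1)CC
F9 | step 8 | (3S)-3-(tert-butylperoxy)-4-methoxy-4-oxobutanoic acid | COC(=O)[C@H](CC(=O)O)OOC(C)(C)C
F10 | step 8 | (3S)-3-(tert-butylperoxy)-4-oxobutanoic acid | O=C[C@H](CC(=O)O)OOC(C)(C)C
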